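The route rests on excising C10, the iodine-bearing sp2 carbon that lies between the C9 ketone and C11 in the cyclopentenone ring (C8–C12, numbering from the ester carbon C1). Without it a four-membered ring of C8, C9, C11 and C12 remains, so the key step adds diiodocarbene to a 1-siloxycyclobutene and lets the strained adduct open: one operation forms C9–C10 and C10–C11, enlarges the ring to five members and delivers the enone with its vinyl iodide. The precursor is the C9=C11 silyl enol ether of a cyclobutanone whose C12 carries the protected tertiary oxygen and the octenyl chain and whose C8 carries the complete C1–C7 chain.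

Key step: step 14

Remark: atoms carry the target numbering throughout (C1 = methyl ester carbon, ring = C8–C12); the enol ether of the key-step precursor is made as the triethylsilyl derivative, a spectator change that keeps its skeleton but tolerates alkoxide and handling better than a trimethylsilyl enol ether; CIP descriptors at C7 and C12 change along the route through priority changes only, not through any change of configuration.

Step 1
Reactants: 1 (3Z)-non-3-en-1-ol
Product: 2 (3Z)-non-3-enoic acid
Conditions: CrO3, H2SO4, H2O, acetone, 0 °C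
Reagents that add atoms: water, O
Why: Jones oxidation takes the primary homoallylic alcohol through the aldehyde hydrate to the carboxylic acid in cold acidic acetone, conditions under which the isolated cis double bond should neither migrate into conjugation nor isomerise.

Step 2
Reactants: 2 (3Z)-non-3-enoic acid
Product: 3 4-methoxybenzyl (3Z)-non-3-enoate
Conditions: PMBCl, KHCO3, DMF, rt
Reagents that add atoms: 4-methoxybenzyl chloride, COc1ccc(CCl)cc1
Why: Carboxylate O-alkylation (SN2 esterification) with the weak base KHCO3 forms the ester without an activated acyl intermediate or a strong base, either of which could pull the beta,gamma double bond into conjugation.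

Step 3
Reactants: 3 4-methoxybenzyl (3Z)-non-3-enoate
Product: 4 1-{[(4Z)-deca-1,4-dien-2-yloxy]methyl}-4-methoxybenzene
Conditions: Cp2TiMe2, toluene, 65 °C, dark
Reagents that add atoms: dimethyltitanocene Cp2TiMe2, C[Ti+2]C.c1cc[cH-]c1.c1cc[cH-]c1
Why: Petasis methylenation, in which Cp2Ti=CH2 generated thermally from Cp2TiMe2 adds to the ester carbonyl and the oxatitanacyclobutane collapses to the 1,1-disubstituted enol ether, is neither acidic nor basic and so should leave the skipped cis-alkene and the benzylic C–O bond alone.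

Step 4
Reactants: 5 methyl hex-5-ynoate
Product: 6 methyl 6-iodohex-5-ynoate
Conditions: NIS, AgNO3 (10 mol%), acetone, rt, dark
Reagents that add atoms: N-iodosuccinimide, O=C1CCC(=O)N1I
Why: Electrophilic iodination of the terminal alkyne C–H by NIS under AgNO3 catalysis is neutral and should not touch the methyl ester, and it turns the alkyne into a precursor for metalation without a strong base.

Step 5
Reactants: 6 methyl 6-iodohex-5-ynoate
Product: 8 methyl 7-oxohept-5-ynoate, via alkynylmagnesium chloride 7 (not isolated)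
Conditions: iPrMgCl·LiCl, THF, −78 °C; DMF, −78 → 0 °C; inverse quench into aqueous KH2PO4
Reagents that add atoms: N,N-dimethylformamide, CN(C)C=O
Why: Iodine–magnesium exchange at the sp carbon is expected to outrun addition of the Grignard reagent to the methyl ester at −78 °C, and the alkynylmagnesium chloride is then formylated by DMF (Bouveault-type aldehyde synthesis), the inverse buffered quench keeping the liberated dimethylamine from adding to the ynal.

Step 6
Reactants: 8 methyl 7-oxohept-5-ynoate; 9 tert-butyl acetate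
Product: 11 1-tert-butyl 9-methyl 3-hydroxynon-4-ynedioate (racemic), via lithium 1-tert-butoxyethenolate 10 (not isolated)
Conditions: 9, LiN(iPr)2, THF, −78 °C; then 8; AcOH, −78 °C
Reagents that add atoms: none
Why: Aldol addition of the preformed lithium enolate of tert-butyl acetate to the highly electrophilic ynal forms C7–C8 far faster than any Claisen attack on the methyl ester at −78 °C, and the C7 configuration is left unset because it is erased in step 7 and set in step 8.

Step 7
Reactants: 11 1-tert-butyl 9-methyl 3-hydroxynon-4-ynedioate (racemic)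
Product: 12 1-tert-butyl 9-methyl 3-oxonon-4-ynedioate
Conditions: Dess–Martin periodinane, CH2Cl2, 0 °C → rt
Reagents that add atoms: none
Why: Dess–Martin oxidation converts the propargylic secondary alcohol into the alkynyl ketone (a beta-keto ester) under nearly neutral conditions that should not affect the alkyne or either ester.

Step 8
Reactants: 12 1-tert-butyl 9-methyl 3-oxonon-4-ynedioate
Product: 13 1-tert-butyl 9-methyl (3R)-3-hydroxynon-4-ynedioate
Conditions: RuCl[(R,R)-TsDPEN](p-cymene) (1 mol%), HCO2H/Et3N (5:2), CH2Cl2, rt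
Reagents that add atoms: none
Why: Noyori asymmetric transfer hydrogenation of the alkynyl ketone, with the alkyne in the position normally taken by an aryl group in the six-membered hydride-transfer transition state, should set C7 as (R) under control of the (R,R)-diamine ligand, the mirror image of the (S)-propargylic alcohols that the (S,S)-catalyst gives from simple ynones.

Step 9
Reactants: 13 1-tert-butyl 9-methyl (3R)-3-hydroxynon-4-ynedioate
Product: 14 1-tert-butyl 9-methyl (3R)-3-[(tert-butyldimethylsilyl)oxy]non-4-ynedioate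
Conditions: TBSCl, imidazole, DMF, rt
Reagents that add atoms: tert-butyldimethylsilyl chloride, CC(C)(C)[Si](C)(C)Cl
Why: Silylation of the secondary alcohol with TBSCl and imidazole is a standard protection that is mild enough to avoid retro-aldol cleavage or dehydration of the beta-hydroxy ester.

Step 10
Reactants: 14 1-tert-butyl 9-methyl (3R)-3-[(tert-butyldimethylsilyl)oxy]non-4-ynedioate
Product: 15 1-tert-butyl 9-methyl (3R,4Z)-3-[(tert-butyldimethylsilyl)oxy]non-4-enedioate
Conditions: H2 (1 atm), Pd/CaCO3 poisoned with Pb(OAc)2, quinoline, EtOAc, rt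
Reagents that add atoms: none
Why: Lindlar semihydrogenation delivers both hydrogens to the same face of the alkyne on the poisoned palladium surface and stops at the alkene, which sets the C5=C6 cis geometry.

Step 11
Reactants: 15 1-tert-butyl 9-methyl (3R,4Z)-3-[(tert-butyldimethylsilyl)oxy]non-4-enedioate
Product: 17 (3R,4Z)-3-[(tert-butyldimethylsilyl)oxy]-9-methoxy-9-oxonon-4-enoic acid, via trimethylsilyl ester 16 (not isolated)
Conditions: TMSOTf, 2,6-lutidine, CH2Cl2, 0 °C; aqueous pH 7 buffer
Reagents that add atoms: none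
Why: Silyl triflate-mediated cleavage of the tert-butyl ester, by O-silylation, loss of 2-methylpropene and hydrolysis of the labile trimethylsilyl ester on work-up, is selective over the methyl ester and, buffered by 2,6-lutidine, should spare the allylic TBS ether.

Step 12
Reactants: 17 (3R,4Z)-3-[(tert-butyldimethylsilyl)oxy]-9-methoxy-9-oxonon-4-enoic acid; 4 1-{[(4Z)-deca-1,4-dien-2-yloxy]methyl}-4-methoxybenzene
Product: 20 methyl (5Z,7S)-7-[(tert-butyldimethylsilyl)oxy]-7-{(1R,2R)-2-[(4-methoxybenzyl)oxy]-2-[(2Z)-oct-2-en-1-yl]-4-oxocyclobutyl}hept-5-enoate, via acid chloride 18 (not isolated), via ketene 19 (not isolated)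
Conditions: 1-chloro-N,N,2-trimethylprop-1-en-1-amine, CH2Cl2, 0 °C → rt; then slow addition to 4 (2 equiv) and Et3N, toluene, 70 °C, continued heating
Reagents that add atoms: none
Why: The neutral chloroenamine converts the acid into the acid chloride without releasing HCl, Et3N dehydrochlorinates it to the monosubstituted ketene, and this undergoes a thermal ketene–enol ether [2+2] cycloaddition in which the ketene carbonyl carbon C9 bonds to the nucleophilic CH2 terminus (C11) and C8 to the oxygen-bearing C12; C8 then equilibrates through the enol under the amine to the isomer with its side chain trans to the octenyl group, whereas C12 is set relative to C7 by a facial preference that is expected to be only moderate, so the (7S,8R,12R) isomer is separated from its (7S,8S,12S) diastereomer by chromatography at this stage.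

Step 13
Reactants: 20 methyl (5Z,7S)-7-[(tert-butyldimethylsilyl)oxy]-7-{(1R,2R)-2-[(4-methoxybenzyl)oxy]-2-[(2Z)-oct-2-en-1-yl]-4-oxocyclobutyl}hept-5-enoate
Product: 22 methyl (5Z,7S)-7-[(tert-butyldimethylsilyl)oxy]-7-{(1R,4R)-4-[(4-methoxybenzyl)oxy]-4-[(2Z)-oct-2-en-1-yl]-2-[(triethylsilyl)oxy]cyclobut-2-en-1-yl}hept-5-enoate, via kinetic lithium enolate 21 (not isolated)
Conditions: LiN(iPr)2 and TESCl premixed (in situ quench), THF, −78 °C
Reagents that add atoms: chlorotriethylsilane, CC[Si](CC)(CC)Cl
Why: Kinetic deprotonation by the hindered lithium amide should remove a proton from the accessible C11 methylene and not the tertiary C8–H flanked by two branched carbons, and the silyl chloride already present traps the enolate on oxygen before it can expel the C12 alkoxide (E1cB), which fixes the enol ether double bond at C9=C11.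

Step 14
Reactants: 22 methyl (5Z,7S)-7-[(tert-butyldimethylsilyl)oxy]-7-{(1R,4R)-4-[(4-methoxybenzyl)oxy]-4-[(2Z)-oct-2-en-1-yl]-2-[(triethylsilyl)oxy]cyclobut-2-en-1-yl}hept-5-enoate; 23 iodoform
Product: 26 methyl (5Z,7S)-7-[(tert-butyldimethylsilyl)oxy]-7-{(1R,2S)-4-iodo-2-[(4-methoxybenzyl)oxy]-2-[(2Z)-oct-2-en-1-yl]-5-oxocyclopent-3-en-1-yl}hept-5-enoate, via diiodocarbene 24 (not isolated), via diiodobicyclopentane 25 (not isolated)
Conditions: 23 (3 equiv), KOtBu (1 M in THF, 2.5 equiv, slow addition), toluene, −40 → 0 °C, dark; aqueous NaHCO3/Na2S2O3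
Reagents that add atoms: none
Why: Proposed new method: KOtBu deprotonates iodoform and the triiodomethanide loses iodide to give diiodocarbene 24, which adds as an electrophile in a [2+1] cheletropic step to the strained, electron-rich C9=C11 double bond of 22 to give housane 25; ionisation of one C10–I bond is then merged with disrotatory cleavage of the central C9–C11 bond (cyclopropyl-to-allyl opening), driven by the C9 siloxy donor and the strain of both small rings, and loss of the triethylsilyl group from the 2-iodo-1-siloxyallyl cation to tert-butoxide leaves the C9 ketone, the C10 iodide and the C10=C11 double bond. The closest known reaction type is the dihalocarbene ring enlargement of cyclic silyl enol ethers with five or more ring atoms to 2-halocycloalk-2-enones, together with the spontaneous opening of 5,5-dihalobicyclopentanes (housanes) to 2,3-dihalocyclopentenes; neither has been shown for a 1-siloxycyclobutene or with diiodocarbene on such a substrate. The cyclopentenone ring (C8–C12) is closed by one-carbon insertion, a [2+1] cycloaddition followed by electrocyclic enlargement of the four-membered ring, and not by an end-to-end cyclisation. No stereocentre is made: C9 and C11 end up sp2, C7 and C12 are not touched, and C8 keeps the trans relation to the octenyl chain that is also the stable arrangement next to the new ketone. The step needs chemoselectivity for the enol ether over the two cis-alkenes, which the far higher nucleophilicity and strain of the siloxycyclobutene and the bulk of the carbene should secure, and regiochemistry of insertion, which the position of the enol ether double bond from step 13 fixes. Slow addition of the base to an excess of iodoform keeps free alkoxide low, which protects the methyl ester, the triethylsilyl enol ether and the beta-silyloxy ketone of the product.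

Step 15
Reactants: 26 methyl (5Z,7S)-7-[(tert-butyldimethylsilyl)oxy]-7-{(1R,2S)-4-iodo-2-[(4-methoxybenzyl)oxy]-2-[(2Z)-oct-2-en-1-yl]-5-oxocyclopent-3-en-1-yl}hept-5-enoate
Product: 27 methyl (5Z,7S)-7-[(tert-butyldimethylsilyl)oxy]-7-{(1R,2S)-2-hydroxy-4-iodo-2-[(2Z)-oct-2-en-1-yl]-5-oxocyclopent-3-en-1-yl}hept-5-enoate
Conditions: DDQ, CH2Cl2/aqueous pH 7 buffer, 0 °C
Reagents that add atoms: none
Why: DDQ oxidises the electron-rich 4-methoxybenzyl ether by hydride abstraction and water hydrolyses the resulting oxocarbenium ion, which frees the tertiary C12 hydroxyl while C7 is still silylated so that no cyclic anisylidene acetal can form with a neighbouring free hydroxyl.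

Step 16
Reactants: 27 methyl (5Z,7S)-7-[(tert-butyldimethylsilyl)oxy]-7-{(1R,2S)-2-hydroxy-4-iodo-2-[(2Z)-oct-2-en-1-yl]-5-oxocyclopent-3-en-1-yl}hept-5-enoate
Product: 28 methyl (5Z,7S)-7-hydroxy-7-{(1R,2S)-2-hydroxy-4-iodo-2-[(2Z)-oct-2-en-1-yl]-5-oxocyclopent-3-en-1-yl}hept-5-enoate
Conditions: HF·pyridine, pyridine, THF, 0 °C → rt
Reagents that add atoms: none
Why: Fluoride-mediated desilylation with pyridine-buffered HF removes the TBS group under mildly acidic conditions, which avoid enolisation at C8 and thereby retro-aldol cleavage or dehydration of the beta-hydroxy ketone.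

Step 17
Reactants: 28 methyl (5Z,7S)-7-hydroxy-7-{(1R,2S)-2-hydroxy-4-iodo-2-[(2Z)-oct-2-en-1-yl]-5-oxocyclopent-3-en-1-yl}hept-5-enoate
Product: 29 methyl (5Z,7S)-7-acetoxy-7-{(1R,2S)-2-hydroxy-4-iodo-2-[(2Z)-oct-2-en-1-yl]-5-oxocyclopent-3-en-1-yl}hept-5-enoate
Conditions: Ac2O, pyridine, CH2Cl2, 0 °C
Reagents that add atoms: acetic anhydride, CC(=O)OC(C)=O
Why: Acylation with acetic anhydride in pyridine is selective for the secondary C7 hydroxyl over the hindered tertiary C12 hydroxyl, and the weak base at 0 °C without an acyl-transfer catalyst should not trigger E1cB loss of the new acetate to the cross-conjugated dienone.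

Compound list
1 | (3Z)-non-3-en-1-ol | CCCCC/C=C\CCO | starting material
2 | (3Z)-non-3-enoic acid | CCCCC/C=C\CC(=O)O | intermediate
3 | 4-methoxybenzyl (3Z)-non-3-enoate | CCCCC/C=C\CC(=O)OCc1ccc(OC)cc1 | intermediate
4 | 1-{[(4Z)-deca-1,4-dien-2-yloxy]methyl}-4-methoxybenzene | C=C(C/C=C\CCCCC)OCc1ccc(OC)cc1 | intermediate
5 | methyl hex-5-ynoate | COC(=O)CCCC#C | starting material
6 | methyl 6-iodohex-5-ynoate | COC(=O)CCCC#CI | intermediate
7 | (6-methoxy-6-oxohex-1-yn-1-yl)magnesium chloride | COC(=O)CCCC#C[Mg]Cl | intermediate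
8 | methyl 7-oxohept-5-ynoate | COC(=O)CCCC#CC=O | intermediate
9 | tert-butyl acetate | CC(=O)OC(C)(C)C | starting material
10 | lithium 1-tert-butoxyethen-1-olate | C=C(O[Li])OC(C)(C)C | intermediate
11 | 1-tert-butyl 9-methyl 3-hydroxynon-4-ynedioate (racemic) | COC(=O)CCCC#CC(O)CC(=O)OC(C)(C)C | intermediate
12 | 1-tert-butyl 9-methyl 3-oxonon-4-ynedioate | COC(=O)CCCC#CC(=O)CC(=O)OC(C)(C)C | intermediate
13 | 1-tert-butyl 9-methyl (3R)-3-hydroxynon-4-ynedioate | COC(=O)CCCC#C[C@H](O)CC(=O)OC(C)(C)C | intermediate
14 | 1-tert-butyl 9-methyl (3R)-3-[(tert-butyldimethylsilyl)oxy]non-4-ynedioate | COC(=O)CCCC#C[C@H](O[Si](C)(C)C(C)(C)C)CC(=O)OC(C)(C)C | intermediate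
15 | 1-tert-butyl 9-methyl (3R,4Z)-3-[(tert-butyldimethylsilyl)oxy]non-4-enedioate | COC(=O)CCC/C=C\[C@H](O[Si](C)(C)C(C)(C)C)CC(=O)OC(C)(C)C | intermediate
16 | 9-methyl 1-trimethylsilyl (3R,4Z)-3-[(tert-butyldimethylsilyl)oxy]non-4-enedioate | COC(=O)CCC/C=C\[C@H](O[Si](C)(C)C(C)(C)C)CC(=O)O[Si](C)(C)C | intermediate
17 | (3R,4Z)-3-[(tert-butyldimethylsilyl)oxy]-9-methoxy-9-oxonon-4-enoic acid | COC(=O)CCC/C=C\[C@H](O[Si](C)(C)C(C)(C)C)CC(=O)O | intermediate
18 | methyl (5Z,7R)-7-[(tert-butyldimethylsilyl)oxy]-9-chloro-9-oxonon-5-enoate | COC(=O)CCC/C=C\[C@H](O[Si](C)(C)C(C)(C)C)CC(=O)Cl | intermediate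
19 | methyl (5Z,7S)-7-[(tert-butyldimethylsilyl)oxy]-9-oxonona-5,8-dienoate (ketene) | COC(=O)CCC/C=C\[C@H](O[Si](C)(C)C(C)(C)C)C=C=O | intermediate
20 | methyl (5Z,7S)-7-[(tert-butyldimethylsilyl)oxy]-7-{(1R,2R)-2-[(4-methoxybenzyl)oxy]-2-[(2Z)-oct-2-en-1-yl]-4-oxocyclobutyl}hept-5-enoate; in target numbering (7S,8R,12R), C7 chain trans to the octenyl group | O=C1C[C@](OCc2ccc(OC)cc2)(C/C=C\CCCCC)[C@H]1[C@H](/C=C\CCCC(=O)OC)O[Si](C)(C)C(C)(C)C | intermediate
21 | lithium enolate of 20 towards C11 (C9=C11 cyclobutenolate) | [Li]OC1=C[C@](OCc2ccc(OC)cc2)(C/C=C\CCCCC)[C@H]1[C@H](/C=C\CCCC(=O)OC)O[Si](C)(C)C(C)(C)C | intermediate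
22 | methyl (5Z,7S)-7-[(tert-butyldimethylsilyl)oxy]-7-{(1R,4R)-4-[(4-methoxybenzyl)oxy]-4-[(2Z)-oct-2-en-1-yl]-2-[(triethylsilyl)oxy]cyclobut-2-en-1-yl}hept-5-enoate (key-step precursor) | CC[Si](CC)(CC)OC1=C[C@](OCc2ccc(OC)cc2)(C/C=C\CCCCC)[C@H]1[C@H](/C=C\CCCC(=O)OC)O[Si](C)(C)C(C)(C)C | intermediate
23 | iodoform (triiodomethane) | IC(I)I | starting material
24 | diiodocarbene | I[C]I | intermediate
25 | 5,5-diiodo-1-[(triethylsilyl)oxy]bicyclo[2.1.0]pentane adduct of 22 (carbene on the ring face anti to the C8 side chain; C7, C8 and C12 as in 22) | CC[Si](CC)(CC)O[C@@]12C(I)(I)[C@@H]1[C@](OCc3ccc(OC)cc3)(C/C=C\CCCCC)[C@H]2[C@H](/C=C\CCCC(=O)OC)O[Si](C)(C)C(C)(C)C | intermediate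
26 | methyl (5Z,7S)-7-[(tert-butyldimethylsilyl)oxy]-7-{(1R,2S)-4-iodo-2-[(4-methoxybenzyl)oxy]-2-[(2Z)-oct-2-en-1-yl]-5-oxocyclopent-3-en-1-yl}hept-5-enoate (key-step product) | CCCCC/C=C\C[C@@]1(OCc2ccc(OC)cc2)C=C(I)C(=O)[C@@H]1[C@H](/C=C\CCCC(=O)OC)O[Si](C)(C)C(C)(C)C | intermediate
27 | methyl (5Z,7S)-7-[(tert-butyldimethylsilyl)oxy]-7-{(1R,2S)-2-hydroxy-4-iodo-2-[(2Z)-oct-2-en-1-yl]-5-oxocyclopent-3-en-1-yl}hept-5-enoate | CCCCC/C=C\C[C@@]1(O)C=C(I)C(=O)[C@@H]1[C@H](/C=C\CCCC(=O)OC)O[Si](C)(C)C(C)(C)C | intermediate
28 | methyl (5Z,7S)-7-hydroxy-7-{(1R,2S)-2-hydroxy-4-iodo-2-[(2Z)-oct-2-en-1-yl]-5-oxocyclopent-3-en-1-yl}hept-5-enoate | CCCCC/C=C\C[C@@]1(O)C=C(I)C(=O)[C@@H]1[C@H](/C=C\CCCC(=O)OC)O | intermediate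
29 | methyl (5Z,7S)-7-acetoxy-7-{(1R,2S)-2-hydroxy-4-iodo-2-[(2Z)-oct-2-en-1-yl]-5-oxocyclopent-3-en-1-yl}hept-5-enoate; in target numbering (7S,8R,12S) | CCCCC/C=C\C[C@@]1(O)C=C(I)C(=O)[C@@H]1[C@H](/C=C\CCCC(=O)OC)OC(C)=O | target

Total step count: 17 steps.
Longest linear sequence: 14 steps (5 to 29, steps 4–17); enol ether 4 is made in 3 steps (steps 1–3) and joins at step 12.

Steps most likely to fail

Step 14 (proposed new method). The carbene may dimerise or be quenched faster than the enol ether captures it. Alkoxide may desilylate the enol ether back to 20, or enolise the product at C8 with loss of the C7 silyloxy group. The housane may also open to an allylic iodide that does not collapse cleanly to the enone. The fallback uses known chemistry, sets out from 20 and comes back at 26. Ring enlargement of cyclobutanone 20 with diazomethane (Et2O/MeOH, 0 °C) should give the cyclopentanone F1; the less substituted C11 is expected to migrate preferentially and the regioisomer would be removed by chromatography. Kinetic enol silylation towards C10 (LiN(iPr)2, TMSCl, THF, −78 °C) should give the trimethylsilyl enol ether F2. Saegusa–Ito dehydrogenation with Pd(OAc)2 in MeCN should give the cyclopentenone F3. Alpha-iodination of this enone with I2 and pyridine in CH2Cl2 then returns to 26.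

Step 12. Bond formation between C8 and C12 may show poor facial selectivity relative to C7, leaving an unfavourable or hard-to-separate mixture of diastereomers. Equilibration at C8 may be incomplete, and the aldoketene may dimerise. The fallback sets out from 14 and comes back at 20. It moves the cycloaddition in front of the semihydrogenation, so that the two faces of the ketene differ by a bulky silyloxy group against a slim alkyne. Cleavage of the tert-butyl ester of 14 (TMSOTf, 2,6-lutidine) through the trimethylsilyl ester F4 should give the alkynyl acid F5. This is converted under the conditions of step 12 through the acid chloride F6 and the ketene F7 into the alkynyl cyclobutanone F8. Lindlar semihydrogenation of F8 (H2, Pd/CaCO3 poisoned with Pb(OAc)2, quinoline), to which the octenyl cis-alkene and the PMB ether are inert, then gives 20.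

Step 17. Base-induced enolisation at C8 may cause E1cB loss of the acetate just installed, or of water before acylation, giving the cross-conjugated dienone. Slow acylation of the hindered secondary alcohol would invite harsher conditions that make this worse. The fallback sets out from 28 and comes back at 29. It replaces base-mediated acylation by enzymatic acyl transfer: a lipase (immobilised Candida antarctica lipase B or Burkholderia cepacia lipase) with vinyl acetate in MTBE at rt. This is neutral and acylates secondary but not tertiary alcohols, so it should convert 28 directly into 29. It makes no new compound (none F0).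

Further compounds
F1 | step 14 | methyl (5Z,7S)-7-[(tert-butyldimethylsilyl)oxy]-7-{(1R,2S)-2-[(4-methoxybenzyl)oxy]-2-[(2Z)-oct-2-en-1-yl]-5-oxocyclopentyl}hept-5-enoate | CCCCC/C=C\C[C@@]1(OCc2ccc(OC)cc2)CCC(=O)[C@@H]1[C@H](/C=C\CCCC(=O)OC)O[Si](C)(C)C(C)(C)C
F2 | step 14 | methyl (5Z,7S)-7-[(tert-butyldimethylsilyl)oxy]-7-{(1R,5R)-5-[(4-methoxybenzyl)oxy]-5-[(2Z)-oct-2-en-1-yl]-2-[(trimethylsilyl)oxy]cyclopent-2-en-1-yl}hept-5-enoate | CCCCC/C=C\C[C@@]1(OCc2ccc(OC)cc2)CC=C(O[Si](C)(C)C)[C@@H]1[C@H](/C=C\CCCC(=O)OC)O[Si](C)(C)C(C)(C)C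
F3 | step 14 | methyl (5Z,7S)-7-[(tert-butyldimethylsilyl)oxy]-7-{(1R,2R)-2-[(4-methoxybenzyl)oxy]-2-[(2Z)-oct-2-en-1-yl]-5-oxocyclopent-3-en-1-yl}hept-5-enoate | CCCCC/C=C\C[C@@]1(OCc2ccc(OC)cc2)C=CC(=O)[C@@H]1[C@H](/C=C\CCCC(=O)OC)O[Si](C)(C)C(C)(C)C
F4 | step 12 | 9-methyl 1-trimethylsilyl (3R)-3-[(tert-butyldimethylsilyl)oxy]non-4-ynedioate | COC(=O)CCCC#C[C@H](O[Si](C)(C)C(C)(C)C)CC(=O)O[Si](C)(C)C
F5 | step 12 | (3R)-3-[(tert-butyldimethylsilyl)oxy]-9-methoxy-9-oxonon-4-ynoic acid | COC(=O)CCCC#C[C@H](O[Si](C)(C)C(C)(C)C)CC(=O)O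
F6 | step 12 | methyl (7R)-7-[(tert-butyldimethylsilyl)oxy]-9-chloro-9-oxonon-5-ynoate | COC(=O)CCCC#C[C@H](O[Si](C)(C)C(C)(C)C)CC(=O)Cl
F7 | step 12 | methyl (7R)-7-[(tert-butyldimethylsilyl)oxy]-9-oxonon-8-en-5-ynoate (ketene) | COC(=O)CCCC#C[C@H](O[Si](C)(C)C(C)(C)C)C=C=O
F8 | step 12 | methyl (7R)-7-[(tert-butyldimethylsilyl)oxy]-7-{(1R,2R)-2-[(4-methoxybenzyl)oxy]-2-[(2Z)-oct-2-en-1-yl]-4-oxocyclobutyl}hept-5-ynoate | O=C1C[C@](OCc2ccc(OC)cc2)(C/C=C\CCCCC)[C@H]1[C@H](C#CCCCC(=O)OC)O[Si](C)(C)C(C)(C)C
F0 | step 17 | none | none
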